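**Retrosynthetic overview**

1. Botcinin I is a tetrahydropyran ring (O–C4–C5–C6–C7–C8) trans-fused at C4–C5 to a δ-lactone ring (C1–C5), with the (E)-4-oxooct-2-enoate on O7. The ester is cut first (acid 31 + alcohol 28), then the lactone C1–O5 bond (oxidative lactonisation of triol 23).
2. The strategy rests on C4, the fully substituted ether carbon of the pyran ring that sits next to the C3 carbinol. O8–C4 is disconnected to the threo 3,4-epoxide 21, which the C8 hydroxyl opens 6-exo with inversion at C4 (pyran ring first, lactone ring second).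
3. Epoxide 21 comes from a Z-allylic alcohol by C5-hydroxyl-directed epoxidation, and C5 from chelation-controlled reduction of Z-enone 17. The C6–C7 bond comes from a syn boron aldol of Z-enone 11 (C1–C6) with (S)-2-silyloxypropanal 14 (C7–C9), which leaves O7 as the only free hydroxyl for benzylation.
4. Enone 11 derives from methyl (S)-3-hydroxy-2-methylpropanoate via a Z-vinyl iodide; aldehyde 14 derives from ethyl (S)-lactate.

Key step: step 13

Remark: backbone carbons keep the target numbering throughout (C1 lactone carbonyl, C2 to C8 along the chain, C9 the methyl on C8); O1, O3, O5, O7 and O8 are the oxygens on those carbons.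

**Route**

Step 1
Reactants: 1 methyl (S)-3-hydroxy-2-methylpropanoate
Product: 2 methyl (S)-3-[(tert-butyldiphenylsilyl)oxy]-2-methylpropanoate
Conditions: t-BuPh2SiCl, imidazole, DMF, 0 °C → rt
Reagents that add atoms: tert-butyl(chloro)diphenylsilane, CC(C)(C)[Si](Cl)(c1ccccc1)c1ccccc1
Why: Imidazole-mediated silylation of the primary alcohol (silyl ether formation); the C2 stereocentre is not involved.

Step 2
Reactants: 2 methyl (S)-3-[(tert-butyldiphenylsilyl)oxy]-2-methylpropanoate
Product: 3 (S)-3-[(tert-butyldiphenylsilyl)oxy]-2-methylpropanal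
Conditions: i-Bu2AlH (1.05 equiv), CH2Cl2, −78 °C; MeOH, aq. sodium potassium tartrate
Reagents that add atoms: none
Why: Low-temperature half-reduction of the methyl ester stops at the aluminium hemiacetal and should release the aldehyde on work-up; it is used at once so that C2 does not epimerise.

Step 3
Reactants: 3 (S)-3-[(tert-butyldiphenylsilyl)oxy]-2-methylpropanal; 4 ethyltriphenylphosphonium iodide
Product: 8 tert-butyl{[(2R,3Z)-4-iodo-2-methylpent-3-en-1-yl]oxy}diphenylsilane, via ethylidenetriphenylphosphorane 5 (not isolated), via (1-iodoethyl)triphenylphosphonium iodide 6 (not isolated), via (1-iodoethylidene)triphenylphosphorane 7 (not isolated)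
Conditions: 4, n-BuLi, THF, 0 °C → rt; I2, −78 °C; NaN(SiMe3)2, −20 °C; then 3, −78 → −20 °C
Reagents that add atoms: iodine, II
Why: Wittig olefination with the α-iodo ylide (Stork–Zhao type) should give the trisubstituted vinyl iodide with iodine cis to the chain (Z), the geometry that later places C5 cis to C2.

Step 4
Reactants: 8 tert-butyl{[(2R,3Z)-4-iodo-2-methylpent-3-en-1-yl]oxy}diphenylsilane; 9 N-methoxy-N-methylpropanamide
Product: 11 (4Z,6R)-7-[(tert-butyldiphenylsilyl)oxy]-4,6-dimethylhept-4-en-3-one, via vinyllithium 10 (not isolated)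
Conditions: t-BuLi (2.1 equiv), Et2O, −78 °C; then 9, −78 → 0 °C; aq. NH4Cl
Reagents that add atoms: none
Why: Iodine–lithium exchange proceeds with retention of alkene geometry, and the vinyllithium acylates the Weinreb amide once through the chelated tetrahedral intermediate (Weinreb ketone synthesis), giving the Z-enone.

Step 5
Reactants: 12 ethyl (S)-lactate
Product: 13 ethyl (S)-2-[(tert-butyldimethylsilyl)oxy]propanoate
Conditions: t-BuMe2SiCl, imidazole, DMF, rt
Reagents that add atoms: tert-butyl(chloro)dimethylsilane, CC(C)(C)[Si](C)(C)Cl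
Why: Imidazole-mediated silylation of the secondary alcohol; the future C8 stereocentre is untouched.

Step 6
Reactants: 13 ethyl (S)-2-[(tert-butyldimethylsilyl)oxy]propanoate
Product: 14 (S)-2-[(tert-butyldimethylsilyl)oxy]propanal
Conditions: i-Bu2AlH (1.05 equiv), Et2O/hexane, −78 °C; aq. sodium potassium tartrate
Reagents that add atoms: none
Why: Half-reduction of the α-silyloxy ester at −78 °C is the standard access to this configurationally labile aldehyde, which is used crude.

Step 7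
Reactants: 11 (4Z,6R)-7-[(tert-butyldiphenylsilyl)oxy]-4,6-dimethylhept-4-en-3-one; 14 (S)-2-[(tert-butyldimethylsilyl)oxy]propanal
Product: 16 (2R,3Z,6R,7R,8S)-8-[(tert-butyldimethylsilyl)oxy]-1-[(tert-butyldiphenylsilyl)oxy]-7-hydroxy-2,4,6-trimethylnon-3-en-5-one, via Z(O)-dibutylboron dienolate 15 (not isolated)
Conditions: Bu2BOTf, i-Pr2NEt, CH2Cl2, −78 °C; then 14, −78 → −20 °C; pH 7 buffer, MeOH, H2O2, 0 °C
Reagents that add atoms: none
Why: Boron aldol reaction: the Z(O)-enolate of the ethyl ketone reacts through a chair (Zimmerman–Traxler) transition state that sets C6/C7 syn, and the α-silyloxy stereocentre of the aldehyde steers attack to the Cornforth/Felkin face, setting C7 anti to C8.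

Step 8
Reactants: 16 (2R,3Z,6R,7R,8S)-8-[(tert-butyldimethylsilyl)oxy]-1-[(tert-butyldiphenylsilyl)oxy]-7-hydroxy-2,4,6-trimethylnon-3-en-5-one
Product: 17 (2R,3Z,6R,7R,8S)-7-(benzyloxy)-8-[(tert-butyldimethylsilyl)oxy]-1-[(tert-butyldiphenylsilyl)oxy]-2,4,6-trimethylnon-3-en-5-one
Conditions: BnOC(=NH)CCl3, TfOH (cat.), cyclohexane/CH2Cl2, 0 °C
Reagents that add atoms: benzyl 2,2,2-trichloroacetimidate, ClC(Cl)(Cl)C(=N)OCc1ccccc1
Why: Acid-catalysed imidate benzylation etherifies the only free hydroxyl without base, so retro-aldol cleavage and silyl migration from O8 are avoided.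

Step 9
Reactants: 17 (2R,3Z,6R,7R,8S)-7-(benzyloxy)-8-[(tert-butyldimethylsilyl)oxy]-1-[(tert-butyldiphenylsilyl)oxy]-2,4,6-trimethylnon-3-en-5-one
Product: 18 (2R,3Z,5S,6S,7R,8S)-7-(benzyloxy)-8-[(tert-butyldimethylsilyl)oxy]-1-[(tert-butyldiphenylsilyl)oxy]-2,4,6-trimethylnon-3-en-5-ol
Conditions: Zn(BH4)2, Et2O, −30 → 0 °C
Reagents that add atoms: none
Why: Chelation-controlled 1,2-reduction: zinc bridges the C5 carbonyl and the C7 benzyloxy oxygen, and hydride adds axially to the half-chair chelate on the face away from the C6 methyl, which should set C5 syn to both C6 and C7.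

Step 10
Reactants: 18 (2R,3Z,5S,6S,7R,8S)-7-(benzyloxy)-8-[(tert-butyldimethylsilyl)oxy]-1-[(tert-butyldiphenylsilyl)oxy]-2,4,6-trimethylnon-3-en-5-ol
Product: 19 (2R,3Z,5S,6S,7R,8S)-7-(benzyloxy)-2,4,6-trimethylnon-3-ene-1,5,8-triol
Conditions: Bu4NF, THF, rt → 40 °C
Reagents that add atoms: none
Why: Fluoride-mediated desilylation removes both silyl ethers; the benzyl ether, the alkene and all stereocentres are inert to fluoride.

Step 11
Reactants: 19 (2R,3Z,5S,6S,7R,8S)-7-(benzyloxy)-2,4,6-trimethylnon-3-ene-1,5,8-triol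
Product: 20 (2R,3Z,5S,6S,7R,8S)-7-(benzyloxy)-5,8-dihydroxy-2,4,6-trimethylnon-3-en-1-yl 2,2-dimethylpropanoate
Conditions: PivCl (1.1 equiv), pyridine, CH2Cl2, −20 → 0 °C
Reagents that add atoms: pivaloyl chloride, CC(C)(C)C(Cl)=O
Why: Sterically selective acylation: the bulky acid chloride should esterify the primary C1 hydroxyl and leave the two hindered secondary hydroxyls free.

Step 12
Reactants: 20 (2R,3Z,5S,6S,7R,8S)-7-(benzyloxy)-5,8-dihydroxy-2,4,6-trimethylnon-3-en-1-yl 2,2-dimethylpropanoate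
Product: 21 (2S,3S,4R,5S,6S,7R,8S)-7-(benzyloxy)-3,4-epoxy-5,8-dihydroxy-2,4,6-trimethylnonyl 2,2-dimethylpropanoate
Conditions: mCPBA, CH2Cl2/aq. NaHCO3 (two-phase), 0 °C
Reagents that add atoms: 3-chloroperbenzoic acid, OOC(=O)c1cccc(Cl)c1
Why: Hydroxyl-directed peracid epoxidation (Henbest type): A(1,3) strain in the Z-allylic alcohol holds C5–H in the alkene plane, so the hydrogen-bonded peracid is delivered to one face and the threo epoxy alcohol should form, setting C3 and the epoxide configuration at C4.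

Step 13
Reactants: 21 (2S,3S,4R,5S,6S,7R,8S)-7-(benzyloxy)-3,4-epoxy-5,8-dihydroxy-2,4,6-trimethylnonyl 2,2-dimethylpropanoate
Product: 22 (2S,3S)-3-[(2R,3S,4S,5R,6S)-5-(benzyloxy)-3-hydroxy-2,4,6-trimethyloxan-2-yl]-3-hydroxy-2-methylpropyl 2,2-dimethylpropanoate
Conditions: camphorsulfonic acid (0.1 equiv), CH2Cl2, 0 °C → rt
Reagents that add atoms: none
Why: Protonation of the epoxide oxygen lengthens the C4–O bond because C4 is tertiary, and the C8 hydroxyl attacks C4 from the side opposite the departing oxygen in a borderline SN2 opening, so O8–C4 forms, the pyran closes and the epoxide oxygen stays on C3 as the free hydroxyl. The closest known reaction type is the acid-catalysed exo-selective cyclisation of hydroxy epoxides used to build tetrahydropyrans in polyether synthesis. The tetrahydropyran ring closes in the 6-exo-tet mode through a chair in which the C5 hydroxyl, C6 methyl, C7 benzyloxy and C8 methyl groups are all equatorial. C4 is the new stereocentre and is fixed by stereospecific inversion of the epoxide carbon, while C3 keeps its oxygen with retention, so the C3/C4 pair follows directly from the threo epoxide of step 12. The step needs attack at C4 by O8 only: C3 is excluded because it is secondary and would give a seven-membered ring, O7 is benzylated so the competing five-membered closure by a free hydroxyl cannot occur, O1 is an ester oxygen, and O5 sits on the carbon next to the epoxide.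

Step 14
Reactants: 22 (2S,3S)-3-[(2R,3S,4S,5R,6S)-5-(benzyloxy)-3-hydroxy-2,4,6-trimethyloxan-2-yl]-3-hydroxy-2-methylpropyl 2,2-dimethylpropanoate
Product: 23 (1S,2S)-1-[(2R,3S,4S,5R,6S)-5-(benzyloxy)-3-hydroxy-2,4,6-trimethyloxan-2-yl]-2-methylpropane-1,3-diol
Conditions: i-Bu2AlH (5 equiv), CH2Cl2, −78 °C; aq. sodium potassium tartrate
Reagents that add atoms: none
Why: Reductive cleavage of the pivalate (ester reduction) frees the C1 hydroxyl without base, leaving the benzyl ether and all stereocentres untouched.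

Step 15
Reactants: 23 (1S,2S)-1-[(2R,3S,4S,5R,6S)-5-(benzyloxy)-3-hydroxy-2,4,6-trimethyloxan-2-yl]-2-methylpropane-1,3-diol
Product: 26 (3R,4S,4aR,6S,7R,8R,8aS)-7-(benzyloxy)-4-hydroxy-3,4a,6,8-tetramethylperhydropyrano[3,2-b]pyran-2-one (lactone O1 on C8a, ring O5 between C4a and C6), via C1 hydroxy aldehyde 24 (not isolated), via six-membered lactol 25 (not isolated)
Conditions: TEMPO (0.2 equiv), PhI(OAc)2 (3 equiv), CH2Cl2, rt
Reagents that add atoms: none
Why: Oxidative lactonisation with the oxoammonium catalyst: the primary alcohol is oxidised chemoselectively to the aldehyde, the C5 hydroxyl adds to it to close the six-membered lactol, and a second oxidation gives the δ-lactone under non-basic conditions that should spare the C2 stereocentre.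

Step 16
Reactants: 26 (3R,4S,4aR,6S,7R,8R,8aS)-7-(benzyloxy)-4-hydroxy-3,4a,6,8-tetramethylperhydropyrano[3,2-b]pyran-2-one
Product: 27 (3R,4S,4aS,6S,7R,8R,8aS)-7-(benzyloxy)-3,4a,6,8-tetramethyl-4-[(triethylsilyl)oxy]perhydropyrano[3,2-b]pyran-2-one
Conditions: Et3SiOTf, 2,6-lutidine, CH2Cl2, −78 → 0 °C
Reagents that add atoms: triethylsilyl trifluoromethanesulfonate, CC[Si](CC)(CC)OS(=O)(=O)C(F)(F)F
Why: Silylation of the hindered C3 hydroxyl with a silyl triflate and a weak hindered base masks it so that only O7 can be acylated later.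

Step 17
Reactants: 27 (3R,4S,4aS,6S,7R,8R,8aS)-7-(benzyloxy)-3,4a,6,8-tetramethyl-4-[(triethylsilyl)oxy]perhydropyrano[3,2-b]pyran-2-one
Product: 28 (3R,4S,4aS,6S,7R,8R,8aS)-7-hydroxy-3,4a,6,8-tetramethyl-4-[(triethylsilyl)oxy]perhydropyrano[3,2-b]pyran-2-one
Conditions: H2 (1 atm), Pd/C, EtOAc, rt
Reagents that add atoms: none
Why: Hydrogenolysis of the benzyl ether over palladium on carbon; the silyl ether and the lactone are inert in ethyl acetate.

Step 18
Reactants: 29 glyoxylic acid monohydrate; 30 hexan-2-one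
Product: 31 (E)-4-oxooct-2-enoic acid
Conditions: pyrrolidine, AcOH, MeOH, 60 °C
Reagents that add atoms: none
Why: Amine-catalysed aldol condensation: the less substituted enamine of the methyl ketone adds to glyoxylic acid and dehydration should give the (E)-4-oxo-2-enoic acid.

Step 19
Reactants: 28 (3R,4S,4aS,6S,7R,8R,8aS)-7-hydroxy-3,4a,6,8-tetramethyl-4-[(triethylsilyl)oxy]perhydropyrano[3,2-b]pyran-2-one; 31 (E)-4-oxooct-2-enoic acid
Product: 33 (3R,4S,4aS,6S,7R,8R,8aS)-3,4a,6,8-tetramethyl-2-oxo-4-[(triethylsilyl)oxy]perhydropyrano[3,2-b]pyran-7-yl (E)-4-oxooct-2-enoate, via O-acylisourea 32 (not isolated)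
Conditions: DCC, DMAP (cat.), CH2Cl2, 0 °C → rt
Reagents that add atoms: none
Why: Steglich esterification (carbodiimide activation, DMAP acyl transfer) of the only free hydroxyl; the C7–O bond is not broken, so C7 keeps its configuration.

Step 20
Reactants: 33 (3R,4S,4aS,6S,7R,8R,8aS)-3,4a,6,8-tetramethyl-2-oxo-4-[(triethylsilyl)oxy]perhydropyrano[3,2-b]pyran-7-yl (E)-4-oxooct-2-enoate
Product: 34 botcinin I, (3R,4S,4aR,6S,7R,8R,8aS)-4-hydroxy-3,4a,6,8-tetramethyl-2-oxoperhydropyrano[3,2-b]pyran-7-yl (E)-4-oxooct-2-enoate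
Conditions: HF·pyridine, pyridine, THF, 0 °C
Reagents that add atoms: none
Why: Fluoride cleavage of the triethylsilyl ether under buffered, weakly acidic conditions that should leave the enone ester, the lactone and C2 untouched.

**Compound list**

1 | methyl (S)-3-hydroxy-2-methylpropanoate | COC(=O)[C@@H](C)CO | starting material
2 | methyl (S)-3-[(tert-butyldiphenylsilyl)oxy]-2-methylpropanoate | COC(=O)[C@@H](C)CO[Si](c1ccccc1)(c1ccccc1)C(C)(C)C | intermediate
3 | (S)-3-[(tert-butyldiphenylsilyl)oxy]-2-methylpropanal | O=C[C@@H](C)CO[Si](c1ccccc1)(c1ccccc1)C(C)(C)C | intermediate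
4 | ethyltriphenylphosphonium iodide | CC[P+](c1ccccc1)(c1ccccc1)c1ccccc1.[I-] | starting material
5 | ethylidenetriphenylphosphorane | CC=P(c1ccccc1)(c1ccccc1)c1ccccc1 | intermediate
6 | (1-iodoethyl)triphenylphosphonium iodide | CC(I)[P+](c1ccccc1)(c1ccccc1)c1ccccc1.[I-] | intermediate
7 | (1-iodoethylidene)triphenylphosphorane | CC(I)=P(c1ccccc1)(c1ccccc1)c1ccccc1 | intermediate
8 | tert-butyl{[(2R,3Z)-4-iodo-2-methylpent-3-en-1-yl]oxy}diphenylsilane (iodine cis to the chain) | I/C(C)=C\[C@@H](C)CO[Si](c1ccccc1)(c1ccccc1)C(C)(C)C | intermediate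
9 | N-methoxy-N-methylpropanamide | CCC(=O)N(C)OC | starting material
10 | [(2E,4R)-5-[(tert-butyldiphenylsilyl)oxy]-4-methylpent-2-en-2-yl]lithium (lithium cis to the chain) | [Li]/C(C)=C\[C@@H](C)CO[Si](c1ccccc1)(c1ccccc1)C(C)(C)C | intermediate
11 | (4Z,6R)-7-[(tert-butyldiphenylsilyl)oxy]-4,6-dimethylhept-4-en-3-one | CCC(=O)/C(C)=C\[C@@H](C)CO[Si](c1ccccc1)(c1ccccc1)C(C)(C)C | intermediate
12 | ethyl (S)-lactate | CCOC(=O)[C@H](C)O | starting material
13 | ethyl (S)-2-[(tert-butyldimethylsilyl)oxy]propanoate | CCOC(=O)[C@H](C)O[Si](C)(C)C(C)(C)C | intermediate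
14 | (S)-2-[(tert-butyldimethylsilyl)oxy]propanal | O=C[C@H](C)O[Si](C)(C)C(C)(C)C | intermediate
15 | dibutyl{[(2Z,4Z,6R)-7-[(tert-butyldiphenylsilyl)oxy]-4,6-dimethylhepta-2,4-dien-3-yl]oxy}borane | C/C=C(\OB(CCCC)CCCC)/C(C)=C\[C@@H](C)CO[Si](c1ccccc1)(c1ccccc1)C(C)(C)C | intermediate
16 | (2R,3Z,6R,7R,8S)-8-[(tert-butyldimethylsilyl)oxy]-1-[(tert-butyldiphenylsilyl)oxy]-7-hydroxy-2,4,6-trimethylnon-3-en-5-one | C[C@H](O[Si](C)(C)C(C)(C)C)[C@H](O)[C@@H](C)C(=O)/C(C)=C\[C@@H](C)CO[Si](c1ccccc1)(c1ccccc1)C(C)(C)C | intermediate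
17 | (2R,3Z,6R,7R,8S)-7-(benzyloxy)-8-[(tert-butyldimethylsilyl)oxy]-1-[(tert-butyldiphenylsilyl)oxy]-2,4,6-trimethylnon-3-en-5-one | C[C@H](O[Si](C)(C)C(C)(C)C)[C@H](OCc1ccccc1)[C@@H](C)C(=O)/C(C)=C\[C@@H](C)CO[Si](c1ccccc1)(c1ccccc1)C(C)(C)C | intermediate
18 | (2R,3Z,5S,6S,7R,8S)-7-(benzyloxy)-8-[(tert-butyldimethylsilyl)oxy]-1-[(tert-butyldiphenylsilyl)oxy]-2,4,6-trimethylnon-3-en-5-ol | C[C@H](O[Si](C)(C)C(C)(C)C)[C@H](OCc1ccccc1)[C@@H](C)[C@H](O)/C(C)=C\[C@@H](C)CO[Si](c1ccccc1)(c1ccccc1)C(C)(C)C | intermediate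
19 | (2R,3Z,5S,6S,7R,8S)-7-(benzyloxy)-2,4,6-trimethylnon-3-ene-1,5,8-triol | C[C@H](O)[C@H](OCc1ccccc1)[C@@H](C)[C@H](O)/C(C)=C\[C@@H](C)CO | intermediate
20 | (2R,3Z,5S,6S,7R,8S)-7-(benzyloxy)-5,8-dihydroxy-2,4,6-trimethylnon-3-en-1-yl 2,2-dimethylpropanoate | C[C@H](O)[C@H](OCc1ccccc1)[C@@H](C)[C@H](O)/C(C)=C\[C@@H](C)COC(=O)C(C)(C)C | intermediate
21 | (2S,3S,4R,5S,6S,7R,8S)-7-(benzyloxy)-3,4-epoxy-5,8-dihydroxy-2,4,6-trimethylnonyl 2,2-dimethylpropanoate (C2 and C5 cis on the epoxide) | C[C@H](O)[C@H](OCc1ccccc1)[C@@H](C)[C@H](O)[C@@]1(C)O[C@H]1[C@@H](C)COC(=O)C(C)(C)C | intermediate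
22 | (2S,3S)-3-[(2R,3S,4S,5R,6S)-5-(benzyloxy)-3-hydroxy-2,4,6-trimethyloxan-2-yl]-3-hydroxy-2-methylpropyl 2,2-dimethylpropanoate | c1ccccc1CO[C@@H]1[C@@H](C)[C@H](O)[C@](C)(O[C@H]1C)[C@@H](O)[C@@H](C)COC(=O)C(C)(C)C | intermediate
23 | (1S,2S)-1-[(2R,3S,4S,5R,6S)-5-(benzyloxy)-3-hydroxy-2,4,6-trimethyloxan-2-yl]-2-methylpropane-1,3-diol | c1ccccc1CO[C@@H]1[C@@H](C)[C@H](O)[C@](C)(O[C@H]1C)[C@@H](O)[C@@H](C)CO | intermediate
24 | C1 aldehyde of triol 23 (3-hydroxy-2-methyl-3-oxanylpropanal, configuration as in 23) | c1ccccc1CO[C@@H]1[C@@H](C)[C@H](O)[C@](C)(O[C@H]1C)[C@@H](O)[C@@H](C)C=O | intermediate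
25 | six-membered lactol from 24 (O5 on C1, both anomers) | c1ccccc1CO[C@@H]1[C@@H](C)[C@@H]2OC(O)[C@H](C)[C@H](O)[C@@]2(C)O[C@H]1C | intermediate
26 | (3R,4S,4aR,6S,7R,8R,8aS)-7-(benzyloxy)-4-hydroxy-3,4a,6,8-tetramethylperhydropyrano[3,2-b]pyran-2-one | c1ccccc1CO[C@@H]1[C@@H](C)[C@@H]2OC(=O)[C@H](C)[C@H](O)[C@@]2(C)O[C@H]1C | intermediate
27 | (3R,4S,4aS,6S,7R,8R,8aS)-7-(benzyloxy)-3,4a,6,8-tetramethyl-4-[(triethylsilyl)oxy]perhydropyrano[3,2-b]pyran-2-one | c1ccccc1CO[C@@H]1[C@@H](C)[C@@H]2OC(=O)[C@H](C)[C@H](O[Si](CC)(CC)CC)[C@@]2(C)O[C@H]1C | intermediate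
28 | (3R,4S,4aS,6S,7R,8R,8aS)-7-hydroxy-3,4a,6,8-tetramethyl-4-[(triethylsilyl)oxy]perhydropyrano[3,2-b]pyran-2-one | O[C@@H]1[C@@H](C)[C@@H]2OC(=O)[C@H](C)[C@H](O[Si](CC)(CC)CC)[C@@]2(C)O[C@H]1C | intermediate
29 | glyoxylic acid monohydrate | OC(O)C(=O)O | starting material
30 | hexan-2-one | CCCCC(C)=O | starting material
31 | (E)-4-oxooct-2-enoic acid | CCCCC(=O)/C=C/C(=O)O | intermediate
32 | O-acylisourea of 31 and dicyclohexylcarbodiimide | CCCCC(=O)/C=C/C(=O)OC(=NC1CCCCC1)NC1CCCCC1 | intermediate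
33 | (3R,4S,4aS,6S,7R,8R,8aS)-3,4a,6,8-tetramethyl-2-oxo-4-[(triethylsilyl)oxy]perhydropyrano[3,2-b]pyran-7-yl (E)-4-oxooct-2-enoate | CCCCC(=O)/C=C/C(=O)O[C@@H]1[C@@H](C)[C@@H]2OC(=O)[C@H](C)[C@H](O[Si](CC)(CC)CC)[C@@]2(C)O[C@H]1C | intermediate
34 | botcinin I | CCCCC(=O)/C=C/C(=O)O[C@@H]1[C@@H](C)[C@@H]2OC(=O)[C@H](C)[C@H](O)[C@@]2(C)O[C@H]1C | target

**Step count**

Total: 20 steps. Longest linear sequence: 17 steps (steps 1–4, 7–17, 19, 20, from compound 1).

**Steps most likely to fail, with fallbacks**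

Step 13 (key ring closure). The risk is that ionisation at C4 runs ahead of ring closure. The isolated hydroxy epoxide could then close through the wrong oxygen (the pivalate carbonyl adding to C3) or rearrange by hydride shift from C5. The fallback removes the ester and never isolates the free hydroxy epoxide. It sets out from allylic alcohol 18: epoxidation with mCPBA (aq. NaHCO3, 0 °C), directed by the C5 hydroxyl exactly as in step 12, should give the epoxy alcohol bis-silyl ether F1. HF·pyridine in THF then removes the secondary silyl group on O8, and the liberated hydroxyl closes onto C4 in the same medium to give the pyran C1 silyl ether F2. Bu4NF removes the remaining silyl group, and the sequence comes back to the route at triol 23, bypassing compounds 19 to 22.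

Step 7 (aldol union). The risk is insufficient facial discrimination at the α-silyloxy aldehyde (the 7,8-syn isomer), or erosion of the Z-enone by γ-deprotonation during enolisation. The fallback puts the C6/C7 pair under auxiliary control and forms the Z-enone last. It sets out from aldehyde 14: an Evans syn aldol with (R)-4-benzyl-3-propionyloxazolidin-2-one (Bu2BOTf, i-Pr2NEt, CH2Cl2, −78 → 0 °C), in which auxiliary and aldehyde bias are matched, should give the imide aldol adduct F3. Transamination with MeNHOMe·HCl and AlMe3 gives the β-hydroxy Weinreb amide F4. Benzylation with benzyl trichloroacetimidate and catalytic TfOH gives the benzyl ether Weinreb amide F5. Addition of vinyllithium 10 (made from 8 as in step 4) at −78 °C then comes back to the route at enone 17.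

Step 12 (directed epoxidation). The risk is poor facial selectivity, because the C1 branch on C2 lies on the hydroxyl-directed face, together with acid-triggered opening of the product during the reaction. The fallback replaces substrate direction by catalyst control under basic buffer. It sets out from 20 and comes back at 21 with no new compound: Shi epoxidation with the L-fructose-derived ketone (the enantiomer of the usual Shi ketone, 1,2:4,5-di-O-isopropylidene-β-L-erythro-2,3-hexodiulo-2,6-pyranose), KHSO5 and K2CO3 in MeCN/dimethoxymethane/water at 0 °C. By the spiro transition-state mnemonic for the C4-methyl/C2 trans pair, this enantiomer should deliver oxygen to the same face as the hydroxyl-directed pathway.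

**Further compounds**

F1 | step 13 | (2S,3S,4R,5S,6S,7R,8S)-7-(benzyloxy)-8-[(tert-butyldimethylsilyl)oxy]-1-[(tert-butyldiphenylsilyl)oxy]-3,4-epoxy-2,4,6-trimethylnonan-5-ol | C[C@H](O[Si](C)(C)C(C)(C)C)[C@H](OCc1ccccc1)[C@@H](C)[C@H](O)[C@@]1(C)O[C@H]1[C@@H](C)CO[Si](c1ccccc1)(c1ccccc1)C(C)(C)C
F2 | step 13 | C1 tert-butyldiphenylsilyl ether of triol 23 | c1ccccc1CO[C@@H]1[C@@H](C)[C@H](O)[C@](C)(O[C@H]1C)[C@@H](O)[C@@H](C)CO[Si](c1ccccc1)(c1ccccc1)C(C)(C)C
F3 | step 7 | (R)-4-benzyl-3-[(2R,3R,4S)-4-[(tert-butyldimethylsilyl)oxy]-3-hydroxy-2-methylpentanoyl]oxazolidin-2-one | C[C@H](O[Si](C)(C)C(C)(C)C)[C@H](O)[C@@H](C)C(=O)N1[C@H](Cc2ccccc2)COC1=O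
F4 | step 7 | (2R,3R,4S)-4-[(tert-butyldimethylsilyl)oxy]-3-hydroxy-N-methoxy-N,2-dimethylpentanamide | C[C@H](O[Si](C)(C)C(C)(C)C)[C@H](O)[C@@H](C)C(=O)N(C)OC
F5 | step 7 | (2R,3R,4S)-3-(benzyloxy)-4-[(tert-butyldimethylsilyl)oxy]-N-methoxy-N,2-dimethylpentanamide | C[C@H](O[Si](C)(C)C(C)(C)C)[C@H](OCc1ccccc1)[C@@H](C)C(=O)N(C)OC
F0 | step 12 | none | none
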